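The route rests on disconnecting the O7–C bond of the dihydrofuran ring that is fused to ring A of the kaempferol unit. The hemiketal carbon is the benzylic carbon of a 4-oxygenated benzyl group on the spiro carbon (C2 of the benzofuranone) and lies 1,5 to the phenolic O7. A single anodic four-electron oxidation of that 4-(methoxymethoxy)benzyl CH2 closes the dihydrofuran ring through O7 and adds the hemiketal hydroxyl from water. Its substrate is the (S)-2-aryl-2-benzylbenzofuran-3-one carrying a free 7-OH and five aryl acetates, reached by Pd-catalysed α-arylation of a benzofuranone with an 8-iodokaempferol ether and asymmetric phase-transfer benzylation.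

Key step: step 13

Abbreviations: TOM = [(triisopropylsilyl)oxy]methyl, MOM = methoxymethyl; flavonoid locants (3, 5, 7, 8, 4') are used for the kaempferol unit and benzofuran locants for the benzofuranone.

Remark: the hemiketal epimer of the target (OH syn to the benzofuranone C=O) is assumed to be the thermodynamic one, and the cinchoninium salt of step 10 is assumed to give S (its cinchonidinium pseudo-enantiomer would be used otherwise).

Step 1
Reactants: 1 kaempferol
Product: 2 kaempferol 3,5,7,4'-tetraacetate
Conditions: Ac2O, pyridine, DMAP (cat.), rt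
Reagents that add atoms: acetic anhydride, CC(=O)OC(C)=O
Why: Nucleophile-catalysed O-acylation of phenols with an anhydride is exhaustive for flavonols and also reaches the hydrogen-bonded 5-OH.

Step 2
Reactants: 2 kaempferol 3,5,7,4'-tetraacetate
Product: 3 kaempferol 3,5,4'-triacetate (7-OH free)
Conditions: PhSH, imidazole (cat.), N-methylpyrrolidone, 0 °C to rt
Reagents that add atoms: none
Why: Chemoselective thiolysis of an aryl ester removes only the acetate of the most acidic phenol (the vinylogous-acid 7-OH), a selectivity established for flavonoid peracetates.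

Step 3
Reactants: 3 kaempferol 3,5,4'-triacetate
Product: 4 7-O-TOM-kaempferol 3,5,4'-triacetate
Conditions: TOM-Cl, iPr2NEt, CH2Cl2, 0 °C to rt
Reagents that add atoms: [(triisopropylsilyl)oxy]methyl chloride, ClCO[Si](C(C)C)(C(C)C)C(C)C
Why: O-Alkylation of the ionised 7-OH with an α-chloro ether (Williamson-type acetal formation) installs an achiral siloxymethyl acetal that survives carbonate, hydroxide, mild acid and hydrogenolysis but is cleaved by fluoride, which is the orthogonality needed in step 12.

Step 4
Reactants: 4 7-O-TOM-kaempferol 3,5,4'-triacetate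
Product: 6 3,5,4'-tri-O-benzyl-7-O-TOM-kaempferol, via 7-O-TOM-kaempferol 5 (not isolated)
Conditions: K2CO3, MeOH/THF, rt, argon; evaporate; BnBr, K2CO3, Bu4NI (cat.), DMF, 70 °C
Reagents that add atoms: benzyl bromide, BrCc1ccccc1
Why: Base-catalysed transesterification frees the three phenols and Williamson benzylation of their phenoxides (forcing conditions for the chelated 5-OH) exchanges base-labile for base-stable protection ahead of the enolate chemistry.

Step 5
Reactants: 6 3,5,4'-tri-O-benzyl-7-O-TOM-kaempferol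
Product: 7 8-iodo-3,5,4'-tri-O-benzyl-7-O-TOM-kaempferol
Conditions: NIS, CF3CO2H (cat.), MeCN, 0 °C to rt
Reagents that add atoms: N-iodosuccinimide, O=C1CCC(=O)N1I
Why: Electrophilic aromatic iodination takes place on ring A, the most electron-rich arene, and at C8 rather than C6 because C8 lies between O7 and the pyranone oxygen while C6 is flanked by two bulky ethers, as is general for 5,7-dialkoxyflavones.

Step 6
Reactants: 8 4,6-dihydroxybenzofuran-3(2H)-one
Product: 9 4,6-bis(benzyloxy)benzofuran-3(2H)-one
Conditions: BnBr, K2CO3, DMF, rt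
Reagents that add atoms: benzyl bromide, BrCc1ccccc1
Why: Williamson etherification of both phenols under mild carbonate conditions is the standard preparation of 4,6-dialkoxybenzofuranones and leaves the C2 methylene largely untouched.

Step 7
Reactants: 7 8-iodo-3,5,4'-tri-O-benzyl-7-O-TOM-kaempferol; 9 4,6-bis(benzyloxy)benzofuran-3(2H)-one
Product: 10 rac-4,6-bis(benzyloxy)-2-(3,5,4'-tri-O-benzyl-7-O-TOM-kaempferol-8-yl)benzofuran-3(2H)-one
Conditions: Pd(OAc)2 (5 mol %), XPhos (10 mol %), K3PO4, toluene, 90 °C, argon; degassed aq. NH4Cl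
Reagents that add atoms: none
Why: Pd-catalysed α-arylation of a ketone enolate with an aryl iodide, with a bulky biarylphosphine to drive reductive elimination at the doubly ortho-substituted C8, joins the halves and stops at monoarylation because the product persists as its stabilised enolate, C2 staying epimerisable so that no stereochemistry is set.

Step 8
Reactants: 11 4-hydroxybenzyl alcohol
Product: 12 4-(methoxymethoxy)benzyl alcohol
Conditions: MOMCl, K2CO3, acetone, 0 °C to rt
Reagents that add atoms: chloromethyl methyl ether, COCCl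
Why: Williamson O-alkylation with chloromethyl methyl ether is selective for the phenoxide because carbonate ionises the phenol but not the benzylic alcohol.

Step 9
Reactants: 12 4-(methoxymethoxy)benzyl alcohol
Product: 13 4-(methoxymethoxy)benzyl bromide
Conditions: CBr4, PPh3, CH2Cl2, 0 °C; used at once
Reagents that add atoms: carbon tetrabromide, BrC(Br)(Br)Br
Why: The Appel reaction converts the benzylic alcohol into the bromide under neutral conditions that spare the MOM acetal.

Step 10
Reactants: 10 rac-2-aryl benzofuranone; 13 4-(methoxymethoxy)benzyl bromide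
Product: 14 (S)-4,6-bis(benzyloxy)-2-[4-(methoxymethoxy)benzyl]-2-(3,5,4'-tri-O-benzyl-7-O-TOM-kaempferol-8-yl)benzofuran-3(2H)-one
Conditions: N-[4-(trifluoromethyl)benzyl]cinchoninium bromide (10 mol %), 50% aq. KOH, toluene, 0 °C, argon
Reagents that add atoms: none
Why: Asymmetric phase-transfer-catalysed alkylation of a 2-aryl cyclic ketone enolate: the cinchona-derived ammonium cation forms a tight ion pair with the enolate and shields one face so that the benzyl bromide attacks the other and sets the quaternary S centre, while C-alkylation is favoured over O-alkylation by the soft electrophile, the non-polar medium and the flanking 4-benzyloxy group.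

Step 11
Reactants: 14 (S)-benzylated hexaether
Product: 16 (S)-4,6-diacetoxy-2-[4-(methoxymethoxy)benzyl]-2-(3,5,4'-tri-O-acetyl-7-O-TOM-kaempferol-8-yl)benzofuran-3(2H)-one, via (S)-pentaphenol 15 (not isolated)
Conditions: H2 (1 atm), Pd/C, THF/EtOAc, rt; filter under argon; Ac2O, pyridine, DMAP (cat.), rt
Reagents that add atoms: acetic anhydride, CC(=O)OC(C)=O
Why: Catalytic hydrogenolysis removes only the five aryl benzyl ethers and nucleophile-catalysed acetylation of the air-sensitive pentaphenol in the same flask installs the electron-withdrawing esters needed in step 13, the quaternary centre being untouched by either operation.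

Step 12
Reactants: 16 (S)-pentaacetate 7-O-TOM ether
Product: 17 (S)-4,6-diacetoxy-2-[4-(methoxymethoxy)benzyl]-2-(3,5,4'-tri-O-acetylkaempferol-8-yl)benzofuran-3(2H)-one (7-OH free)
Conditions: HF·pyridine, THF/pyridine, 0 °C to rt
Reagents that add atoms: none
Why: Fluoride-mediated desilylation of the siloxymethyl acetal gives a hemiformal that collapses to the free 7-OH, under conditions that leave aryl acetates and the MOM ether intact.

Step 13
Reactants: 17 (S)-2-[4-(methoxymethoxy)benzyl]-2-(7-hydroxy-3,5,4'-triacetoxyflavon-8-yl)-4,6-diacetoxybenzofuran-3-one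
Product: 18 target pentaacetate mono-MOM ether (spiro carbon S, hemiketal carbon R)
Conditions: graphite anode, Pt cathode, undivided cell, LiClO4 (0.1 M), MeCN/H2O 9:1, constant current, 4.2 F/mol, rt
Reagents that add atoms: water, O
Why: Proposed new method: one-electron oxidation of the 4-(methoxymethoxy)phenyl ring, loss of a benzylic proton and a second electron transfer give a 4-alkoxybenzyl cation that O7 of ring A captures, and a second two-electron oxidation of the resulting α-aryl cyclic ether gives a 2-aryl oxocarbenium ion that water quenches, the closest known reaction types being the anodic side-chain oxidation of 4-alkoxytoluenes to benzaldehyde acetals and anodic or quinone-mediated benzylic C–H etherification. The dihydrofuran ring closes in a 5-exo mode (O7 onto the exocyclic carbon of the para-quinoid oxocarbenium form), and only the O7–C bond is formed. The spiro carbon is quaternary and untouched, while the new hemiketal carbon is under thermodynamic control through ring–chain equilibration with the hydroxy ketone, which should favour the epimer with OH syn to the benzofuranone carbonyl. The step needs oxidation of one arene among five, which the five acetates and the vinylogous-acid character of the 7-hydroxychromone ring secure by raising the potentials of all other rings, and it cannot over-oxidise because the hemiketal carbon carries no hydrogen. Should water trap the cation before O7 does, the benzylic alcohol is oxidised on to the aryl ketone, which closes to the same hemiketal.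

Step 14
Reactants: 18 target pentaacetate mono-MOM ether
Product: 19 CNP0283000.1 (target)
Conditions: 3 M aq. HCl/THF 1:1, 50 °C
Reagents that add atoms: none
Why: Acid-catalysed hydrolysis of the five aryl esters and the MOM acetal in water instead of an alcohol keeps the hemiketal from becoming a mixed ketal, and acid is chosen over base because the ring-opened form is a non-enolisable 1,3-diketone prone to retro-Claisen cleavage, while the quaternary spiro centre cannot epimerise.

Compound list
1 | kaempferol | O=c1c(O)c(-c2ccc(O)cc2)oc2cc(O)cc(O)c12 | starting material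
2 | kaempferol 3,5,7,4'-tetraacetate | O=c1c(OC(C)=O)c(-c2ccc(OC(C)=O)cc2)oc2cc(OC(C)=O)cc(OC(C)=O)c12 | intermediate
3 | kaempferol 3,5,4'-triacetate (7-OH free) | O=c1c(OC(C)=O)c(-c2ccc(OC(C)=O)cc2)oc2cc(O)cc(OC(C)=O)c12 | intermediate
4 | 7-O-TOM-kaempferol 3,5,4'-triacetate | O=c1c(OC(C)=O)c(-c2ccc(OC(C)=O)cc2)oc2cc(OCO[Si](C(C)C)(C(C)C)C(C)C)cc(OC(C)=O)c12 | intermediate
5 | 7-O-TOM-kaempferol (3-, 5- and 4'-OH free; not isolated) | O=c1c(O)c(-c2ccc(O)cc2)oc2cc(OCO[Si](C(C)C)(C(C)C)C(C)C)cc(O)c12 | intermediate
6 | 3,5,4'-tri-O-benzyl-7-O-TOM-kaempferol | O=c1c(OCc2ccccc2)c(-c2ccc(OCc3ccccc3)cc2)oc2cc(OCO[Si](C(C)C)(C(C)C)C(C)C)cc(OCc3ccccc3)c12 | intermediate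
7 | 8-iodo-3,5,4'-tri-O-benzyl-7-O-TOM-kaempferol | O=c1c(OCc2ccccc2)c(-c2ccc(OCc3ccccc3)cc2)oc2c(I)c(OCO[Si](C(C)C)(C(C)C)C(C)C)cc(OCc3ccccc3)c12 | intermediate
8 | 4,6-dihydroxybenzofuran-3(2H)-one | O=C1COc2cc(O)cc(O)c12 | starting material
9 | 4,6-bis(benzyloxy)benzofuran-3(2H)-one | O=C1COc2cc(OCc3ccccc3)cc(OCc3ccccc3)c12 | intermediate
10 | rac-4,6-bis(benzyloxy)-2-(3,5,4'-tri-O-benzyl-7-O-TOM-kaempferol-8-yl)benzofuran-3(2H)-one (C2–H, epimerisable) | O=C1c2c(OCc3ccccc3)cc(OCc3ccccc3)cc2OC1c1c(OCO[Si](C(C)C)(C(C)C)C(C)C)cc(OCc2ccccc2)c2c(=O)c(OCc3ccccc3)c(-c3ccc(OCc4ccccc4)cc3)oc12 | intermediate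
11 | 4-hydroxybenzyl alcohol | OCc1ccc(O)cc1 | starting material
12 | 4-(methoxymethoxy)benzyl alcohol | COCOc1ccc(CO)cc1 | intermediate
13 | 4-(methoxymethoxy)benzyl bromide | COCOc1ccc(CBr)cc1 | intermediate
14 | (S)-4,6-bis(benzyloxy)-2-[4-(methoxymethoxy)benzyl]-2-(3,5,4'-tri-O-benzyl-7-O-TOM-kaempferol-8-yl)benzofuran-3(2H)-one | O=C1c2c(OCc3ccccc3)cc(OCc3ccccc3)cc2O[C@@]1(Cc1ccc(OCOC)cc1)c1c(OCO[Si](C(C)C)(C(C)C)C(C)C)cc(OCc2ccccc2)c2c(=O)c(OCc3ccccc3)c(-c3ccc(OCc4ccccc4)cc3)oc12 | intermediate
15 | (S)-4,6-dihydroxy-2-[4-(methoxymethoxy)benzyl]-2-(7-O-TOM-kaempferol-8-yl)benzofuran-3(2H)-one (pentaphenol; not isolated) | O=C1c2c(O)cc(O)cc2O[C@@]1(Cc1ccc(OCOC)cc1)c1c(OCO[Si](C(C)C)(C(C)C)C(C)C)cc(O)c2c(=O)c(O)c(-c3ccc(O)cc3)oc12 | intermediate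
16 | (S)-4,6-diacetoxy-2-[4-(methoxymethoxy)benzyl]-2-(3,5,4'-tri-O-acetyl-7-O-TOM-kaempferol-8-yl)benzofuran-3(2H)-one | O=C1c2c(OC(C)=O)cc(OC(C)=O)cc2O[C@@]1(Cc1ccc(OCOC)cc1)c1c(OCO[Si](C(C)C)(C(C)C)C(C)C)cc(OC(C)=O)c2c(=O)c(OC(C)=O)c(-c3ccc(OC(C)=O)cc3)oc12 | intermediate
17 | (S)-4,6-diacetoxy-2-[4-(methoxymethoxy)benzyl]-2-(3,5,4'-tri-O-acetylkaempferol-8-yl)benzofuran-3(2H)-one (7-OH free; key-step precursor) | O=C1c2c(OC(C)=O)cc(OC(C)=O)cc2O[C@@]1(Cc1ccc(OCOC)cc1)c1c(O)cc(OC(C)=O)c2c(=O)c(OC(C)=O)c(-c3ccc(OC(C)=O)cc3)oc12 | intermediate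
18 | target pentaacetate mono-MOM ether: 4,6-diacetoxybenzofuran-3-one spiro-linked at C2 (S) to a 2-hydroxy-2-[4-(methoxymethoxy)phenyl]-2,3-dihydrofuran (hemiketal carbon R, OH syn to the benzofuranone C=O) fused through O7 and C8 to 3,5,4'-tri-O-acetylkaempferol | O=C1c2c(OC(C)=O)cc(OC(C)=O)cc2O[C@@]12c1c(cc(OC(C)=O)c3c(=O)c(OC(C)=O)c(-c4ccc(OC(C)=O)cc4)oc13)O[C@]2(O)c1ccc(OCOC)cc1 | intermediate
19 | CNP0283000.1: 4,6-dihydroxybenzofuran-3-one spiro-linked at C2 (S) to a 2-hydroxy-2-(4-hydroxyphenyl)-2,3-dihydrofuran (hemiketal carbon R) fused through O7 and C8 to kaempferol | O=C1c2c(O)cc(O)cc2O[C@@]12c1c(cc(O)c3c(=O)c(O)c(-c4ccc(O)cc4)oc13)O[C@]2(O)c1ccc(O)cc1 | target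

Total step count: 14. Longest linear sequence: 11 steps (kaempferol 1 to target 19 through steps 1–5, 7 and 10–14).

Steps most likely to fail

Step 13 (proposed new method). The arene radical cation may fragment at the weak benzylic C–C bond, expelling the 4-alkoxybenzyl cation from the captodatively stabilised quaternary carbon, faster than it loses a benzylic proton. The free 7-OH may also be oxidised competitively, the benzylic cation may suffer a 1,2-aryl shift, and anodically generated acid may strip the MOM acetal. The fallback moves the oxidation one stage earlier and changes its kind, setting out from 16. DDQ in aqueous dioxane at 80 °C, the established hydride-abstraction oxidation of 4-alkoxybenzyl methylenes to aryl ketones, should convert the benzyl group with O7 still masked into the (R)-4,6-diacetoxy-2-[4-(methoxymethoxy)benzoyl]-2-(3,5,4'-tri-O-acetyl-7-O-TOM-kaempferol-8-yl)benzofuran-3(2H)-one F1 (same spatial arrangement as 16; the descriptor changes with the CIP ranking). HF·pyridine then removes the TOM group, and the freed 7-OH adds to the new ketone, so the hemiketal ring closes by ring–chain tautomerism and the route is rejoined at 18.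

Step 7. Oxidative addition or reductive elimination at the doubly ortho-substituted C8 may be too slow, so that protodeiodination of 7 takes over, or the product enolate may be lost to autoxidation. The fallback makes the C8–C2 bond as an aryl–heteroaryl bond, setting out from 9 and 7. Silylation of 9 (TBSOTf, Et3N, CH2Cl2) should give the aromatic 4,6-bis(benzyloxy)-3-[(tert-butyldimethylsilyl)oxy]benzofuran F2. C2-lithiation and borylation (n-BuLi, THF, −78 °C, then 2-isopropoxy-4,4,5,5-tetramethyl-1,3,2-dioxaborolane) should give its 2-pinacolboronate F3. Suzuki–Miyaura coupling with 7 (Pd(OAc)2, SPhos, K3PO4, toluene/H2O, 80 °C), a coupling type with precedent at C8 of flavones, should give the 2-(kaempferol-8-yl)-3-silyloxybenzofuran F4. Selective cleavage of the enol silyl ether (Cs2CO3, DMF/H2O, degassed) returns the route to 10.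

Step 10. Facial discrimination by the chiral ion pair may be poor at this very hindered enolate, whose two faces are each flanked by an ortho substituent of the 8-aryl group. The fallback gives up asymmetric induction for resolution, setting out from 10 and 13. Alkylation under achiral phase transfer (Bu4NBr, 50% aq. KOH, toluene) should give the racemic benzylated hexaether F5. Preparative chromatography on a cellulose-derived chiral stationary phase should separate it into 14, where the route is rejoined, and the (R)-enantiomer F6, which is discarded.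

Further compounds
F1 | step 13 | (R)-4,6-diacetoxy-2-[4-(methoxymethoxy)benzoyl]-2-(3,5,4'-tri-O-acetyl-7-O-TOM-kaempferol-8-yl)benzofuran-3(2H)-one | O=C1c2c(OC(C)=O)cc(OC(C)=O)cc2O[C@@]1(C(=O)c1ccc(OCOC)cc1)c1c(OCO[Si](C(C)C)(C(C)C)C(C)C)cc(OC(C)=O)c2c(=O)c(OC(C)=O)c(-c3ccc(OC(C)=O)cc3)oc12
F2 | step 7 | 4,6-bis(benzyloxy)-3-[(tert-butyldimethylsilyl)oxy]benzofuran | CC(C)(C)[Si](C)(C)Oc1coc2cc(OCc3ccccc3)cc(OCc3ccccc3)c12
F3 | step 7 | 4,6-bis(benzyloxy)-3-[(tert-butyldimethylsilyl)oxy]-2-(4,4,5,5-tetramethyl-1,3,2-dioxaborolan-2-yl)benzofuran | CC(C)(C)[Si](C)(C)Oc1c(B2OC(C)(C)C(C)(C)O2)oc2cc(OCc3ccccc3)cc(OCc3ccccc3)c12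
F4 | step 7 | 4,6-bis(benzyloxy)-3-[(tert-butyldimethylsilyl)oxy]-2-(3,5,4'-tri-O-benzyl-7-O-TOM-kaempferol-8-yl)benzofuran | CC(C)(C)[Si](C)(C)Oc1c(-c2c(OCO[Si](C(C)C)(C(C)C)C(C)C)cc(OCc3ccccc3)c3c(=O)c(OCc4ccccc4)c(-c4ccc(OCc5ccccc5)cc4)oc23)oc2cc(OCc3ccccc3)cc(OCc3ccccc3)c12
F5 | step 10 | rac-4,6-bis(benzyloxy)-2-[4-(methoxymethoxy)benzyl]-2-(3,5,4'-tri-O-benzyl-7-O-TOM-kaempferol-8-yl)benzofuran-3(2H)-one | O=C1c2c(OCc3ccccc3)cc(OCc3ccccc3)cc2OC1(Cc1ccc(OCOC)cc1)c1c(OCO[Si](C(C)C)(C(C)C)C(C)C)cc(OCc2ccccc2)c2c(=O)c(OCc3ccccc3)c(-c3ccc(OCc4ccccc4)cc3)oc12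
F6 | step 10 | (R)-4,6-bis(benzyloxy)-2-[4-(methoxymethoxy)benzyl]-2-(3,5,4'-tri-O-benzyl-7-O-TOM-kaempferol-8-yl)benzofuran-3(2H)-one | O=C1c2c(OCc3ccccc3)cc(OCc3ccccc3)cc2O[C@]1(Cc1ccc(OCOC)cc1)c1c(OCO[Si](C(C)C)(C(C)C)C(C)C)cc(OCc2ccccc2)c2c(=O)c(OCc3ccccc3)c(-c3ccc(OCc4ccccc4)cc3)oc12
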